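**Plan**

Ring locants: C1 = CMe2, C2 = CH2, C3 = CH(OH), C4 = CH2, C5 = C(Me)=, C6 = =C(alkynyl). Cut 1 is the C6–C(sp) bond (Sonogashira) into hydroxy cyclohexenyl triflate 11 and C21 polyenynal 14; cut 2 takes the alkyne of 14 back to one aldehyde of all-E crocetin dialdehyde 12.
Cut 3, in the ring: the bonds C1–C2 and C3–C4 together, as a retro-[4+2] of the cyclohexene, whose only C=C (C5=C6) lies opposite the C2–C3 edge.
Enabling feature: carbinol carbon C3 is 1,4 to the sp2 carbon C6. With C6 as a silyl enol ether carbon, the diene CH2=C(Me)–C(OSi)=CMe2 is polarised so that its CMe2 end (C1) bonds to the CH2 of methyl vinyl ketone and its CH2 end (C4) to the acyl-bearing carbon.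
Forward order: enone → silyl dienol ether → ring by enantioselective Diels–Alder reaction → enol triflate at C6 → Baeyer–Villiger shift of the acetyl helper to acetoxy at C3 → alcohol → chain joined last at C6.
Helpers: the acetyl group activates the dienophile and is then turned into the C3 oxygen; the silyloxy group steers the regiochemistry and becomes the triflate leaving group.
Stereochemistry: C3 (R) is set by the chiral oxazaborolidinium catalyst in the cycloaddition and kept with retention in the Baeyer–Villiger shift; the seven E double bonds are bought with 12 and are not touched.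

Key step: step 3

Assumption: the (R)-configured catalyst is taken to expose the same face of methyl vinyl ketone as of acrylate esters (the face that leads to the (S)-cyclohex-3-enecarboxylate from buta-1,3-diene); because the CIP order of the two ring CH2 groups is reversed in 7, this face corresponds to (R), and the (S)-configured catalyst would be used should the sense prove opposite.

**Route**

Step 1
Reactants: 1 N-methoxy-N,2-dimethylpropanamide; 2 isopropenylmagnesium bromide
Product: 4 2,4-dimethylpent-1-en-3-one, via magnesium chelate 3 (not isolated)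
Conditions: THF, −10 → 0 °C; then poured into cold 1 M HCl
Reagents that add atoms: none
Why: Weinreb ketone synthesis: the chelated tetrahedral adduct 3 resists a second addition and collapses to the enone only on the cold acidic quench, which keeps the liberated amine protonated so that it does not add to the enone.

Step 2
Reactants: 4 2,4-dimethylpent-1-en-3-one
Product: 5 [(2,4-dimethylpenta-1,3-dien-3-yl)oxy]tri(propan-2-yl)silane
Conditions: TIPSOTf, Et3N, CH2Cl2, 0 → 23 °C
Reagents that add atoms: triisopropylsilyl trifluoromethanesulfonate, CC(C)[Si](OS(=O)(=O)C(F)(F)F)(C(C)C)C(C)C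
Why: Soft enolisation of an enone with a silyl triflate and a tertiary amine: the only acidic hydrogen is the tertiary one of the isopropyl group, so O-silylation should give the cross-conjugated silyl dienol ether as one isomer (the enol carbon carries two methyl groups, so there is no E/Z question).

Step 3
Reactants: 5 [(2,4-dimethylpenta-1,3-dien-3-yl)oxy]tri(propan-2-yl)silane; 6 but-3-en-2-one (methyl vinyl ketone)
Product: 7 1-[(1R)-3,5,5-trimethyl-4-{[tri(propan-2-yl)silyl]oxy}cyclohex-3-en-1-yl]ethan-1-one
Conditions: (3aR)-1-(2-methylphenyl)-3,3-diphenyltetrahydro-1H,3H-pyrrolo[1,2-c][1,3,2]oxazaborole (20 mol %), Tf2NH (17 mol %), CH2Cl2, −78 → −20 °C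
Reagents that add atoms: none
Why: Catalytic enantioselective Diels–Alder reaction of a 2-silyloxy-1,3-diene with an enone bound through its carbonyl oxygen to a chiral cationic oxazaborolidinium Lewis acid (closest known type: this catalyst class with 2-(triisopropylsilyloxy)buta-1,3-diene and acrylates or enones); the [4+2] is concerted but strongly asynchronous, the bond from the enol-ether carbon (CMe2 end of the diene) to the β-CH2 of the enone leading with Mukaiyama–Michael character and the bond from the α-carbon to the diene CH2 end following. The cyclohexene ring closes by intermolecular suprafacial [4+2] cycloaddition, which makes the CMe2–CH2 and CH(acyl)–CH2 bonds and places the C=C in the ring between the methyl-bearing and the silyloxy-bearing carbons. The one new stereocentre (acetyl-bearing carbon, R) is fixed by the catalyst, whose aryl groups shield one face of the coordinated enone so that the diene adds to the open face; endo/exo plays no role because neither diene terminus is stereogenic. The step needs regioselectivity (1,4 relation of silyloxy carbon and acetyl carbon), secured by the silyloxy group, which makes the CMe2 terminus the nucleophilic end and outweighs the three methyl groups, and by sterics, since the quaternary carbon forms from the unsubstituted CH2 of the dienophile. It also needs cycloaddition to win over open-chain Michael addition, secured by the bulky triisopropylsilyl group, which resists silyl transfer, and by a slight deficit of Tf2NH, which leaves no free acid to cleave the enol ether.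

Step 4
Reactants: 7 1-[(1R)-3,5,5-trimethyl-4-{[tri(propan-2-yl)silyl]oxy}cyclohex-3-en-1-yl]ethan-1-one
Product: 9 (4R)-4-acetyl-2,6,6-trimethylcyclohex-1-en-1-yl trifluoromethanesulfonate, via cesium enolate 8 (not isolated)
Conditions: CsF, PhNTf2 (excess), DME, 23 °C
Reagents that add atoms: N-phenylbis(trifluoromethanesulfonimide), O=S(=O)(N(c1ccccc1)S(=O)(=O)C(F)(F)F)C(F)(F)F
Why: Fluoride-triggered conversion of a silyl enol ether into an enol triflate: CsF removes the silyl group and the regiodefined tetrasubstituted enolate 8 (its other α-carbon is quaternary) should be O-sulfonylated by the excess PhNTf2 before it exchanges protons with the methyl ketone, so that the stereocentre survives.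

Step 5
Reactants: 9 (4R)-4-acetyl-2,6,6-trimethylcyclohex-1-en-1-yl trifluoromethanesulfonate
Product: 10 (1R)-3,5,5-trimethyl-4-[(trifluoromethanesulfonyl)oxy]cyclohex-3-en-1-yl acetate
Conditions: mCPBA, CH2Cl2, 23 → 40 °C
Reagents that add atoms: 3-chloroperoxybenzoic acid, OOC(=O)c1cccc(Cl)c1
Why: Baeyer–Villiger oxidation: the secondary ring carbon migrates in preference to methyl with retention of configuration, which turns the acetyl helper into the acetate of the (R)-alcohol, while the enol triflate C=C is deactivated toward the electrophilic peracid by the triflyloxy group.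

Step 6
Reactants: 10 (1R)-3,5,5-trimethyl-4-[(trifluoromethanesulfonyl)oxy]cyclohex-3-en-1-yl acetate
Product: 11 (4R)-4-hydroxy-2,6,6-trimethylcyclohex-1-en-1-yl trifluoromethanesulfonate
Conditions: i-Bu2AlH, CH2Cl2, −78 °C; aqueous KNaC4H4O6 work-up
Reagents that add atoms: none
Why: Reductive cleavage of the acetate by an aluminium hydride at low temperature, to which the alkenyl triflate is inert; the stereocentre is not involved.

Step 7
Reactants: 12 (2E,4E,6E,8E,10E,12E,14E)-2,6,11,15-tetramethylhexadeca-2,4,6,8,10,12,14-heptaenedial (crocetin dialdehyde)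
Product: 14 (2E,4E,6E,8E,10E,12E,14E)-2,6,11,15-tetramethylheptadeca-2,4,6,8,10,12,14-heptaen-16-ynal, via lithium diazo alkoxide 13 (not isolated)
Conditions: Me3SiCHN2 (0.9 equiv), n-BuLi, THF, −78 → 0 °C, dark
Reagents that add atoms: (trimethylsilyl)diazomethane, C[Si](C)(C)C=[N+]=[N-]
Why: Colvin homologation: lithiated (trimethylsilyl)diazomethane adds 1,2 to one aldehyde to give 13, which on warming should extrude lithium trimethylsilanolate and N2 with 1,2-hydrogen shift to the terminal alkyne; the aprotic conditions avoid alcohol addition to the enal, and a deficit of reagent with recovery of 12 favours mono-reaction of the symmetric dialdehyde.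

Step 8
Reactants: 11 (4R)-4-hydroxy-2,6,6-trimethylcyclohex-1-en-1-yl trifluoromethanesulfonate; 14 (2E,4E,6E,8E,10E,12E,14E)-2,6,11,15-tetramethylheptadeca-2,4,6,8,10,12,14-heptaen-16-ynal
Product: 15 (2E,4E,6E,8E,10E,12E,14E)-17-[(4R)-4-hydroxy-2,6,6-trimethylcyclohex-1-en-1-yl]-2,6,11,15-tetramethylheptadeca-2,4,6,8,10,12,14-heptaen-16-ynal
Conditions: Pd(PPh3)4 (5 mol %), CuI (10 mol %), Et3N, DMF, 23 → 45 °C, argon, dark
Reagents that add atoms: none
Why: Sonogashira coupling: zerovalent palladium inserts into the alkenyl C–OTf bond, the copper acetylide of 14 transmetalates and reductive elimination forms the C(sp2)–C(sp) bond; free hydroxyl and aldehyde are tolerated, the tertiary amine cannot condense with the aldehyde, and no alkene geometry or stereocentre is touched.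

**Compound list**

1 | N-methoxy-N,2-dimethylpropanamide | CC(C)C(=O)N(C)OC | starting material
2 | isopropenylmagnesium bromide | CC(=C)[Mg]Br | starting material
3 | bromomagnesium 3-[methoxy(methyl)amino]-2,4-dimethylpent-1-en-3-olate (magnesium chelate) | CC(C)C(O[Mg]Br)(N(C)OC)C(C)=C | intermediate
4 | 2,4-dimethylpent-1-en-3-one | CC(C)C(=O)C(C)=C | intermediate
5 | [(2,4-dimethylpenta-1,3-dien-3-yl)oxy]tri(propan-2-yl)silane | CC(C)=C(O[Si](C(C)C)(C(C)C)C(C)C)C(C)=C | intermediate
6 | but-3-en-2-one (methyl vinyl ketone) | CC(=O)C=C | starting material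
7 | 1-[(1R)-3,5,5-trimethyl-4-{[tri(propan-2-yl)silyl]oxy}cyclohex-3-en-1-yl]ethan-1-one | CC1=C(O[Si](C(C)C)(C(C)C)C(C)C)C(C)(C)C[C@H](C(C)=O)C1 | intermediate
8 | cesium (4R)-4-acetyl-2,6,6-trimethylcyclohex-1-en-1-olate | CC1=C([O-])C(C)(C)C[C@H](C(C)=O)C1.[Cs+] | intermediate
9 | (4R)-4-acetyl-2,6,6-trimethylcyclohex-1-en-1-yl trifluoromethanesulfonate | CC1=C(OS(=O)(=O)C(F)(F)F)C(C)(C)C[C@H](C(C)=O)C1 | intermediate
10 | (1R)-3,5,5-trimethyl-4-[(trifluoromethanesulfonyl)oxy]cyclohex-3-en-1-yl acetate | CC1=C(OS(=O)(=O)C(F)(F)F)C(C)(C)C[C@H](OC(C)=O)C1 | intermediate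
11 | (4R)-4-hydroxy-2,6,6-trimethylcyclohex-1-en-1-yl trifluoromethanesulfonate | CC1=C(OS(=O)(=O)C(F)(F)F)C(C)(C)C[C@H](O)C1 | intermediate
12 | (2E,4E,6E,8E,10E,12E,14E)-2,6,11,15-tetramethylhexadeca-2,4,6,8,10,12,14-heptaenedial (crocetin dialdehyde) | O=C/C(C)=C/C=C/C(C)=C/C=C/C=C(C)/C=C/C=C(\C)C=O | starting material
13 | lithium (3E,5E,7E,9E,11E,13E,15E)-1-diazo-3,7,12,16-tetramethyl-17-oxo-1-(trimethylsilyl)heptadeca-3,5,7,9,11,13,15-heptaen-2-olate | [Li+].[O-]C(C(=[N+]=[N-])[Si](C)(C)C)/C(C)=C/C=C/C(C)=C/C=C/C=C(C)/C=C/C=C(\C)C=O | intermediate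
14 | (2E,4E,6E,8E,10E,12E,14E)-2,6,11,15-tetramethylheptadeca-2,4,6,8,10,12,14-heptaen-16-ynal | C#C/C(C)=C/C=C/C(C)=C/C=C/C=C(C)/C=C/C=C(\C)C=O | intermediate
15 | (2E,4E,6E,8E,10E,12E,14E)-17-[(4R)-4-hydroxy-2,6,6-trimethylcyclohex-1-en-1-yl]-2,6,11,15-tetramethylheptadeca-2,4,6,8,10,12,14-heptaen-16-ynal | CC1=C(C#C/C(C)=C/C=C/C(C)=C/C=C/C=C(C)/C=C/C=C(\C)C=O)C(C)(C)C[C@H](O)C1 | target

**Step count**

Total steps: 8. Longest linear sequence: 7 (steps 1 to 6, then step 8); step 7 prepares the chain fragment in parallel.

**Steps most likely to fail**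

1. Step 3. The twisted, fully substituted diene may react too slowly at low temperature. Silyl transfer may divert the first-formed adduct to an open-chain Michael product. The catalyst may discriminate the enone faces poorly. The fallback takes the stereocentre from an enzymatic kinetic resolution; it sets out from 5 (with 6) and comes back at 11. Thermal cycloaddition without catalyst (toluene, 120 °C, sealed tube, a trace of 2,6-di-tert-butyl-4-methylphenol) should give racemic 1-[3,5,5-trimethyl-4-(triisopropylsilyloxy)cyclohex-3-en-1-yl]ethan-1-one F1 with the same silyloxy-directed regiochemistry. The conditions of step 4 should then give racemic 4-acetyl-2,6,6-trimethylcyclohex-1-en-1-yl trifluoromethanesulfonate F2, and those of step 5 racemic 3,5,5-trimethyl-4-(trifluoromethanesulfonyloxy)cyclohex-3-en-1-yl acetate F3. Hydrolysis of F3 with lipase B from Candida antarctica (phosphate buffer pH 7, tert-butyl methyl ether, 30 °C) is expected, by the empirical rule for lipases and secondary alcohols, to cleave the (R)-acetate. This should give 11 and leave (1S)-3,5,5-trimethyl-4-(trifluoromethanesulfonyloxy)cyclohex-3-en-1-yl acetate F4, which is removed by chromatography.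

2. Step 8. Slow oxidative addition at the hindered tetrasubstituted alkenyl triflate may let the terminal polyenyne dimerise oxidatively or oligomerise. The long polyenal may also isomerise or decompose under palladium and amine.

3. Step 4. Proton exchange between the liberated enolate 8 and the methyl ketone may lead to sulfonylation of the acetyl enolate or to epimerisation at the acetyl-bearing carbon. The fallback uses a dienophile without an enolisable ketone; it sets out from 5 and comes back at 9. Cycloaddition of 5 with purchased 2,2,2-trifluoroethyl acrylate under the catalyst of step 3 should give 2,2,2-trifluoroethyl (1R)-3,5,5-trimethyl-4-(triisopropylsilyloxy)cyclohex-3-ene-1-carboxylate F5. CsF and PhNTf2 in DME should give 2,2,2-trifluoroethyl (1R)-3,5,5-trimethyl-4-(trifluoromethanesulfonyloxy)cyclohex-3-ene-1-carboxylate F6, whose ester α-hydrogen is far less acidic. MeNH(OMe)·HCl with i-PrMgCl (THF, −20 °C) should give (1R)-N-methoxy-N,3,5,5-tetramethyl-4-(trifluoromethanesulfonyloxy)cyclohex-3-ene-1-carboxamide F7. MeMgBr (THF, −20 °C) should then give 9.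

**Further compounds**

F1 | step 3 | racemic 1-[3,5,5-trimethyl-4-(triisopropylsilyloxy)cyclohex-3-en-1-yl]ethan-1-one | CC1=C(O[Si](C(C)C)(C(C)C)C(C)C)C(C)(C)CC(C(C)=O)C1
F2 | step 3 | racemic 4-acetyl-2,6,6-trimethylcyclohex-1-en-1-yl trifluoromethanesulfonate | CC1=C(OS(=O)(=O)C(F)(F)F)C(C)(C)CC(C(C)=O)C1
F3 | step 3 | racemic 3,5,5-trimethyl-4-(trifluoromethanesulfonyloxy)cyclohex-3-en-1-yl acetate | CC1=C(OS(=O)(=O)C(F)(F)F)C(C)(C)CC(OC(C)=O)C1
F4 | step 3 | (1S)-3,5,5-trimethyl-4-(trifluoromethanesulfonyloxy)cyclohex-3-en-1-yl acetate | CC1=C(OS(=O)(=O)C(F)(F)F)C(C)(C)C[C@@H](OC(C)=O)C1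
F5 | step 4 | 2,2,2-trifluoroethyl (1R)-3,5,5-trimethyl-4-(triisopropylsilyloxy)cyclohex-3-ene-1-carboxylate | CC1=C(O[Si](C(C)C)(C(C)C)C(C)C)C(C)(C)C[C@H](C(=O)OCC(F)(F)F)C1
F6 | step 4 | 2,2,2-trifluoroethyl (1R)-3,5,5-trimethyl-4-(trifluoromethanesulfonyloxy)cyclohex-3-ene-1-carboxylate | CC1=C(OS(=O)(=O)C(F)(F)F)C(C)(C)C[C@H](C(=O)OCC(F)(F)F)C1
F7 | step 4 | (1R)-N-methoxy-N,3,5,5-tetramethyl-4-(trifluoromethanesulfonyloxy)cyclohex-3-ene-1-carboxamide | CC1=C(OS(=O)(=O)C(F)(F)F)C(C)(C)C[C@H](C(=O)N(C)OC)C1
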